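Tetralin numbering is used throughout: C1 bears the guaiacyl ring, C2 and C3 bear C9 and C10, C4 is CH2, ring A is C4a, C5–C8, C8a, ring B is the carbocycle. Compound numbers are those of the list after the steps.

## Analysis of the target

Target 20 is a 1-aryl-1,2,3,4-tetrahydronaphthalene whose ring A carries OMe on C6, OH on C7 and OMe on C8. The three stereocentres are contiguous, (1R,2S,3S): the aryl group and C9 are trans, C9 and C10 are trans, so the aryl group and C10 are cis and all three groups can be equatorial. C2 can be corrected by equilibration as long as C9 is a carbonyl group, but C1 and C3 cannot. C1 is doubly benzylic and sits peri to the C8 methoxy group, which makes O8 the most hindered oxygen of ring A and pushes the aryl group out of the ring plane in any 1,4-dihydro intermediate. The two electron-rich phenols are easily oxidized, and a 1,4-dihydronaphthalene intermediate can lose two hydrogen atoms to a naphthalene, which would erase C1. The hard parts are the absolute configuration at C1, which has no neighbouring heteroatom to direct it, and a 1,2,3-trioxygenated ring A in which only the middle oxygen is free. The strategy rests on the edge C4a–C8a that ring B shares with ring A: C5 and C8 flank it, so ring A can arrive as a 1,4-benzoquinone whose unsubstituted C=C becomes C4a–C8a, while C1 to C4 come from a 1-aryl-1,3-diene.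

## Retrosynthetic reasoning

**O10–Si and O7–CH3 (20 ⇒ 19 ⇒ 18).** The last two operations are heteroatom deprotections. The O7 methyl group is the price of using a symmetric quinone. It is cleaved from 18, where no ester or benzyl ether is left for a soft sulfur nucleophile to attack and no acidic C–H remains. The forward step has to pick the doubly flanked methoxy group of ring A out of four methoxy groups.

**C9 oxidation level and C2 configuration (18 ⇒ 17 ⇒ 16).** C9 is kept as a methyl ester up to 17 because the ester makes C2 epimerizable. In 16 the three ring B substituents are all cis; base equilibration has to move the ester to the opposite face, which gives the all-equatorial arrangement of the target.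

**C2–H and C3–H (16 ⇒ 15).** Removing these two hydrogen atoms gives the tetrasubstituted alkene C2=C3 of 15. C1 is then the only stereocentre, and C3 is set from it: the forward saturation must come from the face opposite the pseudoaxial aryl group. The C10 oxygen is carried as a silyl ether so that it survives this step and cannot lactonize onto the C2 ester, which would lock the 2,3-cis arrangement.

**O8–CH3 and the aromatic state of ring A (15 ⇒ 14 ⇒ 12).** Phenol 14 is traced back to the cis-fused enedione 12. O5 must go and O8 must stay. In 12 the two carbonyl groups differ in their surroundings (C8 is next to the aryl-bearing C1, C5 is next to CH2), so 1,2-reduction at C5 followed by dehydration and enolization does this without having to tell two phenols apart.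

**C1–C8a and C4–C4a (12 ⇒ 11 + 2).** Both bonds of ring B that end on the shared edge are cut in a retro-[4+2]. This is the only disconnection that gives two achiral pieces of similar size and builds ring B, C1 and the whole ring A carbon frame in one step. The forward reaction must control the site on 2, the orientation of 11 on the activated quinone, endo approach and the quinone face.

**C2–C3 of the diene (11 ⇒ 10 + 5).** The central sigma bond of the diene is cut into an alkenyl bromide and an alkenyl boronate. The coupling must keep the double-bond geometry of 10, because only a diene with the aryl group trans to C3 can reach the s-cis form.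

**C1=C2 of the diene (10 ⇒ 9 + 8).** The trisubstituted alkene comes from an aldehyde and a bromophosphonate. The olefination must place the ester cis to the aryl group, which is the less stable geometry and therefore needs a kinetically controlled method.

**Building blocks (5 ⇒ 4 ⇒ 3; 8 ⇒ 7 ⇒ 6; 2 ⇒ 1).** These are one- or two-step functional group changes on commercial materials: silylation and borylation of 3, bromination of 6, and para-oxidation of 1.

## Alternatives that were turned down

**Alternative 1:** The disconnection is C2–C3 and C1–C8a. The forward step is a laccase oxidation of the tethered ferulate–sinapate diester A1 (diol tether of the required handedness) in air: the two phenoxyl radicals couple at their β carbons, and the syringyl ring then attacks the guaiacyl quinone methide to give the bridged dihydronaphthalene diester A2. In its favour, it is the shortest route, it needs no protecting groups, and ring A arrives with the 6-OMe, 7-OH, 8-OMe pattern already in place. Both C2 and C3 end up α to esters and can be equilibrated after the C3=C4 bond is saturated. Against it, a ferulate radical also couples through O4 and C5, so β–β cross-coupling has to beat those modes, homo-coupling and oligomerization. A2 is still a phenol and stays a substrate for the enzyme. The configuration at C1 depends on relay from the diol tether through a nine-membered ring in a radical and quinone methide cascade, for which there is no predictive model. On step count and on ring A this alternative is stronger. The chosen route offers a catalyst-controlled C1 with an established binding model and purely ionic, stepwise chemistry afterwards.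

**Alternative 2:** The disconnection is C1–C2. In the forward step a diarylprolinol silyl ether turns the aldehyde of A3 into an enamine while acid ionizes the para-hydroxybenzhydrol to a quinone methide; intramolecular 1,6-addition closes ring B and gives the all-trans aldehyde A4. In its favour, ring A is complete from the start with O7 as a benzyl ether, the free guaiacyl phenol is exactly what triggers the quinone methide, and C2 stays correctable next to the aldehyde. Against it, A3 needs its C3 stereocentre made beforehand in a separate asymmetric operation, plus a diaryl carbinol next to a methoxy group. The key step then sets only C1 irreversibly, and its selectivity depends on whether catalyst and C3 cooperate. On the ring A oxygen pattern it is stronger than the chosen route and on catalytic control it is equal. The chosen route is more convergent: it builds ring B and C1 from two achiral fragments in one step.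

**Alternative 3:** The disconnection is C1–C2 and C3–C4. Irradiation of the ortho-benzyl benzaldehyde A5 gives a hydroxy-ortho-quinodimethane that is trapped by di-(−)-menthyl fumarate A6 to give the hydroxytetralin diester A7. In its favour, it is convergent, the 2,3-trans relationship comes directly from the fumarate geometry, one reduction turns both esters into C9 and C10, and the extra C4 hydroxyl can leave by hydrogenolysis together with the benzyl groups. Against it, the absolute configuration rests on a stoichiometric ester auxiliary acting without a chelating Lewis acid, where facial bias is usually weak. The dienol geometry and endo or exo approach decide C1 relative to C2, and the hydrogen to be abstracted sits between two arenes next to a methoxy group. On the C2/C3 relationship and on ring A it is as strong or stronger. The chosen route offers catalytic control of absolute configuration instead.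

Key step: step 7

Remark on the chemistry: the hand of the catalyst in step 7 is fixed in a first screen, in which the sense of induction would be checked on 14.

## Route

Step 1
Reactants: 1 2,3-dimethoxyphenol
Product: 2 2,3-dimethoxy-1,4-benzoquinone
Conditions: (KSO3)2NO, KH2PO4, H2O–acetone, 0 °C → rt
Reagents that add atoms: potassium nitrosodisulfonate (Fremy's salt), [K+].[K+].[O]N(S(=O)(=O)[O-])S(=O)(=O)[O-]
Why: Teuber oxidation: the phenoxyl radical is trapped by a second nitroxide at the free para position and collapses to the para-quinone.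

Step 2
Reactants: 3 2-bromoprop-2-en-1-ol
Product: 4 [(2-bromoprop-2-en-1-yl)oxy]tri(propan-2-yl)silane
Conditions: TIPSCl, imidazole, CH2Cl2, 0 °C → rt
Reagents that add atoms: chlorotri(propan-2-yl)silane, CC(C)[Si](Cl)(C(C)C)C(C)C
Why: Standard silylation of a primary alcohol; the triisopropylsilyl ether is chosen because it survives the later acid, methoxide, hydride and hydrogenation steps.

Step 3
Reactants: 4 [(2-bromoprop-2-en-1-yl)oxy]tri(propan-2-yl)silane
Product: 5 4,4,5,5-tetramethyl-2-{3-[(triisopropylsilyl)oxy]prop-1-en-2-yl}-1,3,2-dioxaborolane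
Conditions: B2pin2, PdCl2(PPh3)2 (3 mol%), PPh3, KOPh, toluene, 50 °C
Reagents that add atoms: bis(pinacolato)diboron, CC1(C)OB(OC1(C)C)B1OC(C)(C)C(C)(C)O1
Why: Miyaura borylation of a 1,1-disubstituted alkenyl bromide; phenoxide is the mild base that allows transmetalation without coupling of the product boronate.

Step 4
Reactants: 6 methyl 2-[bis(2,2,2-trifluoroethoxy)phosphoryl]acetate
Product: 8 methyl 2-bromo-2-[bis(2,2,2-trifluoroethoxy)phosphoryl]acetate, via dibromophosphonoacetate 7 (not isolated)
Conditions: Br2, NaOH, H2O, 0 °C; then SnCl2·2H2O, EtOH–H2O, 0 °C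
Reagents that add atoms: bromine, BrBr
Why: Exhaustive bromination of the acidic methylene with hypobromite, then removal of one bromine by a two-electron reductant; this avoids the mixtures that direct monobromination gives.

Step 5
Reactants: 8 methyl 2-bromo-2-[bis(2,2,2-trifluoroethoxy)phosphoryl]acetate; 9 4-(benzyloxy)-3-methoxybenzaldehyde
Product: 10 methyl (E)-3-[4-(benzyloxy)-3-methoxyphenyl]-2-bromoprop-2-enoate
Conditions: t-BuOK, 18-crown-6, THF, −78 °C
Reagents that add atoms: none
Why: Horner–Wadsworth–Emmons olefination of the Still–Gennari type: the electron-poor phosphonate makes elimination from the kinetically preferred adduct fast and irreversible, which places the ester cis to the aryl group and bromine trans to it.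

Step 6
Reactants: 10 methyl (E)-3-[4-(benzyloxy)-3-methoxyphenyl]-2-bromoprop-2-enoate; 5 4,4,5,5-tetramethyl-2-{3-[(triisopropylsilyl)oxy]prop-1-en-2-yl}-1,3,2-dioxaborolane
Product: 11 methyl (Z)-3-[4-(benzyloxy)-3-methoxyphenyl]-2-{3-[(triisopropylsilyl)oxy]prop-1-en-2-yl}prop-2-enoate
Conditions: Pd(PPh3)4 (5 mol%), K3PO4, dioxane–H2O, 60 °C
Reagents that add atoms: none
Why: Suzuki–Miyaura coupling; oxidative addition and reductive elimination keep the geometry at the alkenyl carbon, so the new C2–C3 bond takes the place of bromine and the aryl group ends up trans to C3, on the outside of the diene.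

Step 7
Reactants: 11 methyl (Z)-3-[4-(benzyloxy)-3-methoxyphenyl]-2-{3-[(triisopropylsilyl)oxy]prop-1-en-2-yl}prop-2-enoate; 2 2,3-dimethoxy-1,4-benzoquinone
Product: 12 methyl (1S,4aR,8aS)-1-[4-(benzyloxy)-3-methoxyphenyl]-6,7-dimethoxy-5,8-dioxo-3-{[(triisopropylsilyl)oxy]methyl}-1,4,4a,5,8,8a-hexahydronaphthalene-2-carboxylate
Conditions: 3,3-diphenyl-1-(o-tolyl)tetrahydro-1H,3H-pyrrolo[1,2-c][1,3,2]oxazaborole (20 mol%, of the enantiomeric series that gives 12), Tf2NH (18 mol%), CH2Cl2, −78 → −40 °C
Reagents that add atoms: none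
Why: Protonation of the oxazaborolidine nitrogen by triflimide gives a cationic boron Lewis acid that binds one carbonyl of 2 on the lone pair next to the vinylic C–H, which in turn contacts the ring oxygen of the catalyst; the closest known reaction type is the oxazaborolidinium-catalysed enantioselective Diels–Alder reaction of 1,4-benzoquinones with 1-substituted dienes, applied here to a diene with an ester on C2. The reaction is a concerted but strongly asynchronous [4+2] cycloaddition, suprafacial on both partners, and ring B is closed in this single intermolecular step by the bonds C4–C4a (the more advanced one) and C1–C8a. Site selectivity needs no help, because the methoxy-bearing C=C of 2 is a doubly donor-substituted, electron-rich alkene and inert as a dienophile. Orientation matters although 2 is symmetric, because the bound carbonyl makes the two ends of the reacting C=C different: the CH2 terminus C4 of 11 is the more nucleophilic end (the developing positive charge is then held at the aryl-bearing C1 and at C3 while the ester sits at the node C2) and bonds to the carbon β to the bound carbonyl, so the bound carbonyl becomes C8. C8a and C4a are set by the quinone face that the catalyst leaves open, since a C-phenyl group of the catalyst lies over the other face, and C1 is set relative to C8a by the endo rule with the aryl group outside, as fixed by the Z geometry of 11. Attack on the Re face of the α-carbon of the bound enone unit (C=O > Cβ > H) in this orientation would give the mirror image of 12, so the enantiomer of the diphenylprolinol-derived catalyst that leaves the Si face open is used. Because C4a and C8a are lost on aromatization, the enantiomeric purity of everything downstream is the product of face, orientation and endo selectivity in this step. The ester of 11 can also bind boron, which is why a fairly high catalyst loading is planned.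

Step 8
Reactants: 12 methyl (1S,4aR,8aS)-1-[4-(benzyloxy)-3-methoxyphenyl]-6,7-dimethoxy-5,8-dioxo-3-{[(triisopropylsilyl)oxy]methyl}-1,4,4a,5,8,8a-hexahydronaphthalene-2-carboxylate
Product: 14 methyl (1R)-1-[4-(benzyloxy)-3-methoxyphenyl]-8-hydroxy-6,7-dimethoxy-3-{[(triisopropylsilyl)oxy]methyl}-1,4-dihydronaphthalene-2-carboxylate, via C5 carbinol 13 (not isolated)
Conditions: NaBH4, CeCl3·7H2O, MeOH–CH2Cl2, −78 °C; then TsOH·H2O (cat.), CH2Cl2, rt
Reagents that add atoms: none
Why: Luche 1,2-reduction should take the C5 carbonyl, which is flanked by CH2, in preference to the C8 carbonyl, which is screened by the cis aryl group on C1. Acid then ionizes the allylic carbinol, C4a loses a proton and the C8 ketone enolizes, so ring A becomes aromatic with O5 gone and O8 as the phenol; C1 is not touched.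

Step 9
Reactants: 14 methyl (1R)-1-[4-(benzyloxy)-3-methoxyphenyl]-8-hydroxy-6,7-dimethoxy-3-{[(triisopropylsilyl)oxy]methyl}-1,4-dihydronaphthalene-2-carboxylate
Product: 15 methyl (1R)-1-[4-(benzyloxy)-3-methoxyphenyl]-6,7,8-trimethoxy-3-{[(triisopropylsilyl)oxy]methyl}-1,4-dihydronaphthalene-2-carboxylate
Conditions: MeI, K2CO3, DMF, rt
Reagents that add atoms: iodomethane, CI
Why: Williamson methylation of the only free phenol; carbonate is too weak a base to deprotonate C1–H or C4–H, so the alkene stays where it is.

Step 10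
Reactants: 15 methyl (1R)-1-[4-(benzyloxy)-3-methoxyphenyl]-6,7,8-trimethoxy-3-{[(triisopropylsilyl)oxy]methyl}-1,4-dihydronaphthalene-2-carboxylate
Product: 16 methyl (1R,2R,3S)-1-(4-hydroxy-3-methoxyphenyl)-6,7,8-trimethoxy-3-{[(triisopropylsilyl)oxy]methyl}-1,2,3,4-tetrahydronaphthalene-2-carboxylate
Conditions: H2 (20 bar), Pd(OH)2/C, EtOAc, rt
Reagents that add atoms: none
Why: Heterogeneous syn hydrogenation; the aryl group on C1 is pseudoaxial (allylic strain with the C2 ester, peri strain with the O8 methyl) and covers one face, so both hydrogen atoms arrive from the other face. This sets C3 with C10 cis to the aryl group as in the target and leaves the ester cis as well, to be corrected in step 11; the aryl benzyl ether is hydrogenolysed in the same operation.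

Step 11
Reactants: 16 methyl (1R,2R,3S)-1-(4-hydroxy-3-methoxyphenyl)-6,7,8-trimethoxy-3-{[(triisopropylsilyl)oxy]methyl}-1,2,3,4-tetrahydronaphthalene-2-carboxylate
Product: 17 methyl (1R,2S,3S)-1-(4-hydroxy-3-methoxyphenyl)-6,7,8-trimethoxy-3-{[(triisopropylsilyl)oxy]methyl}-1,2,3,4-tetrahydronaphthalene-2-carboxylate
Conditions: NaOMe, MeOH, 50 °C; then AcOH
Reagents that add atoms: none
Why: Reversible enolization at C2 under thermodynamic control moves the ester trans to both neighbours, which is the arrangement with all three groups equatorial; C1 and C3 carry no acidic hydrogen and stay fixed.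

Step 12
Reactants: 17 methyl (1R,2S,3S)-1-(4-hydroxy-3-methoxyphenyl)-6,7,8-trimethoxy-3-{[(triisopropylsilyl)oxy]methyl}-1,2,3,4-tetrahydronaphthalene-2-carboxylate
Product: 18 4-[(1R,2S,3S)-2-(hydroxymethyl)-6,7,8-trimethoxy-3-{[(triisopropylsilyl)oxy]methyl}-1,2,3,4-tetrahydronaphthalen-1-yl]-2-methoxyphenol
Conditions: LiAlH4, THF, 0 °C → rt; aq. potassium sodium tartrate
Reagents that add atoms: none
Why: Hydride reduction of the ester to the primary alcohol C9; once the carbonyl is gone C2 can no longer epimerize.

Step 13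
Reactants: 18 4-[(1R,2S,3S)-2-(hydroxymethyl)-6,7,8-trimethoxy-3-{[(triisopropylsilyl)oxy]methyl}-1,2,3,4-tetrahydronaphthalen-1-yl]-2-methoxyphenol
Product: 19 (1R,2S,3S)-1-(4-hydroxy-3-methoxyphenyl)-2-(hydroxymethyl)-6,8-dimethoxy-3-{[(triisopropylsilyl)oxy]methyl}-1,2,3,4-tetrahydronaphthalen-7-ol
Conditions: NaSEt, DMF, 110 °C; then aq. NH4Cl
Reagents that add atoms: none
Why: SN2 demethylation by thiolate; the C7 methoxy group is flanked by two methoxy groups, is twisted out of conjugation and leaves as a phenoxide held between two ether oxygens, so it should be the preferred leaving group. The guaiacyl methoxy group is protected by the phenoxide next to it, because its cleavage would put a second negative charge on adjacent oxygens.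

Step 14
Reactants: 19 (1R,2S,3S)-1-(4-hydroxy-3-methoxyphenyl)-2-(hydroxymethyl)-6,8-dimethoxy-3-{[(triisopropylsilyl)oxy]methyl}-1,2,3,4-tetrahydronaphthalen-7-ol
Product: 20 (1R,2S,3S)-1-(4-hydroxy-3-methoxyphenyl)-2,3-bis(hydroxymethyl)-6,8-dimethoxy-1,2,3,4-tetrahydronaphthalen-7-ol
Conditions: TBAF, THF, 0 °C → rt
Reagents that add atoms: none
Why: Fluoride cleaves the Si–O bond and frees C10–OH; no other group in the molecule responds to these conditions.

## Compound list

1 | 2,3-dimethoxyphenol | COc1cccc(O)c1OC | starting material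
2 | 2,3-dimethoxy-1,4-benzoquinone | COC1=C(OC)C(=O)C=CC1=O | intermediate
3 | 2-bromoprop-2-en-1-ol | OCC(Br)=C | starting material
4 | [(2-bromoprop-2-en-1-yl)oxy]tri(propan-2-yl)silane | C=C(Br)CO[Si](C(C)C)(C(C)C)C(C)C | intermediate
5 | 4,4,5,5-tetramethyl-2-{3-[(triisopropylsilyl)oxy]prop-1-en-2-yl}-1,3,2-dioxaborolane | C=C(CO[Si](C(C)C)(C(C)C)C(C)C)B1OC(C)(C)C(C)(C)O1 | intermediate
6 | methyl 2-[bis(2,2,2-trifluoroethoxy)phosphoryl]acetate | COC(=O)CP(=O)(OCC(F)(F)F)OCC(F)(F)F | starting material
7 | methyl 2,2-dibromo-2-[bis(2,2,2-trifluoroethoxy)phosphoryl]acetate | COC(=O)C(Br)(Br)P(=O)(OCC(F)(F)F)OCC(F)(F)F | intermediate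
8 | methyl 2-bromo-2-[bis(2,2,2-trifluoroethoxy)phosphoryl]acetate (racemic) | COC(=O)C(Br)P(=O)(OCC(F)(F)F)OCC(F)(F)F | intermediate
9 | 4-(benzyloxy)-3-methoxybenzaldehyde | COc1cc(C=O)ccc1OCc1ccccc1 | starting material
10 | methyl (E)-3-[4-(benzyloxy)-3-methoxyphenyl]-2-bromoprop-2-enoate | COC(=O)/C(Br)=C\c1ccc(OCc2ccccc2)c(OC)c1 | intermediate
11 | methyl (Z)-3-[4-(benzyloxy)-3-methoxyphenyl]-2-{3-[(triisopropylsilyl)oxy]prop-1-en-2-yl}prop-2-enoate | COC(=O)/C(=C\c1ccc(OCc2ccccc2)c(OC)c1)C(=C)CO[Si](C(C)C)(C(C)C)C(C)C | intermediate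
12 | methyl (1S,4aR,8aS)-1-[4-(benzyloxy)-3-methoxyphenyl]-6,7-dimethoxy-5,8-dioxo-3-{[(triisopropylsilyl)oxy]methyl}-1,4,4a,5,8,8a-hexahydronaphthalene-2-carboxylate (cis-fused endo adduct, H1, H4a and H8a all cis) | COc1cc([C@@H]2[C@@H]3C(=O)C(OC)=C(OC)C(=O)[C@@H]3CC(CO[Si](C(C)C)(C(C)C)C(C)C)=C2C(=O)OC)ccc1OCc1ccccc1 | intermediate
13 | methyl (1S,4aR,8aS)-1-[4-(benzyloxy)-3-methoxyphenyl]-5-hydroxy-6,7-dimethoxy-8-oxo-3-{[(triisopropylsilyl)oxy]methyl}-1,4,4a,5,8,8a-hexahydronaphthalene-2-carboxylate (C5 configuration left open, both epimers converge) | COc1cc([C@@H]2[C@@H]3C(=O)C(OC)=C(OC)C(O)[C@@H]3CC(CO[Si](C(C)C)(C(C)C)C(C)C)=C2C(=O)OC)ccc1OCc1ccccc1 | intermediate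
14 | methyl (1R)-1-[4-(benzyloxy)-3-methoxyphenyl]-8-hydroxy-6,7-dimethoxy-3-{[(triisopropylsilyl)oxy]methyl}-1,4-dihydronaphthalene-2-carboxylate | COc1cc([C@@H]2c3c(O)c(OC)c(OC)cc3CC(CO[Si](C(C)C)(C(C)C)C(C)C)=C2C(=O)OC)ccc1OCc1ccccc1 | intermediate
15 | methyl (1R)-1-[4-(benzyloxy)-3-methoxyphenyl]-6,7,8-trimethoxy-3-{[(triisopropylsilyl)oxy]methyl}-1,4-dihydronaphthalene-2-carboxylate | COc1cc([C@@H]2c3c(OC)c(OC)c(OC)cc3CC(CO[Si](C(C)C)(C(C)C)C(C)C)=C2C(=O)OC)ccc1OCc1ccccc1 | intermediate
16 | methyl (1R,2R,3S)-1-(4-hydroxy-3-methoxyphenyl)-6,7,8-trimethoxy-3-{[(triisopropylsilyl)oxy]methyl}-1,2,3,4-tetrahydronaphthalene-2-carboxylate (all cis) | COc1cc([C@@H]2c3c(OC)c(OC)c(OC)cc3C[C@H](CO[Si](C(C)C)(C(C)C)C(C)C)[C@@H]2C(=O)OC)ccc1O | intermediate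
17 | methyl (1R,2S,3S)-1-(4-hydroxy-3-methoxyphenyl)-6,7,8-trimethoxy-3-{[(triisopropylsilyl)oxy]methyl}-1,2,3,4-tetrahydronaphthalene-2-carboxylate (all trans) | COc1cc([C@@H]2c3c(OC)c(OC)c(OC)cc3C[C@H](CO[Si](C(C)C)(C(C)C)C(C)C)[C@H]2C(=O)OC)ccc1O | intermediate
18 | 4-[(1R,2S,3S)-2-(hydroxymethyl)-6,7,8-trimethoxy-3-{[(triisopropylsilyl)oxy]methyl}-1,2,3,4-tetrahydronaphthalen-1-yl]-2-methoxyphenol | COc1cc([C@@H]2c3c(OC)c(OC)c(OC)cc3C[C@H](CO[Si](C(C)C)(C(C)C)C(C)C)[C@H]2CO)ccc1O | intermediate
19 | (1R,2S,3S)-1-(4-hydroxy-3-methoxyphenyl)-2-(hydroxymethyl)-6,8-dimethoxy-3-{[(triisopropylsilyl)oxy]methyl}-1,2,3,4-tetrahydronaphthalen-7-ol | COc1cc([C@@H]2c3c(OC)c(O)c(OC)cc3C[C@H](CO[Si](C(C)C)(C(C)C)C(C)C)[C@H]2CO)ccc1O | intermediate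
20 | (1R,2S,3S)-1-(4-hydroxy-3-methoxyphenyl)-2,3-bis(hydroxymethyl)-6,8-dimethoxy-1,2,3,4-tetrahydronaphthalen-7-ol | COc1cc([C@@H]2c3c(cc(OC)c(O)c3OC)C[C@H](CO)[C@H]2CO)ccc1O | target

## Step count and least certain steps

Total step count: 14. Longest linear sequence: 11 steps (steps 2, 3, 6–14 from 3, or equally steps 4, 5, 6–14 from 6).

**Step 7 (key step).** The most likely failure is erosion of enantiomeric purity: competition between the two orientations of 11 on the bound quinone, or some exo approach, both feed the mirror-image series once ring A is aromatic. Slow turnover is also possible because the diene ester competes with the quinone for boron, and the adduct may enolize to the hydroquinone during isolation. The fallback replaces asymmetric catalysis by resolution. It sets out from 11 and 2, which are combined without a chiral catalyst (toluene, 70 °C) to give 12 together with its mirror image, the (1R,4aS,8aR) adduct F1. The mixture is taken through step 8, where the mirror-image C5 carbinol F2 is not isolated, to 14 and its mirror image, the (1S) phenol F3. The two phenols are separated by preparative chromatography on a chiral stationary phase, and the fallback returns to the route at 14.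

**Step 8.** The most likely failure is incomplete discrimination between the two carbonyl groups, since reduction at C8 followed by dehydration leads to the regioisomeric phenol, or enolization of 12 before the hydride arrives. The fallback makes the distinction on the aromatic hydroquinone instead. It sets out from 12, which Et3N in CH2Cl2 enolizes to the 5,8-dihydroxy-6,7-dimethoxy-1,4-dihydronaphthalene ester F4. One equivalent of PhNTf2 with K2CO3 at 0 °C sulfonylates the less hindered oxygen and gives the O5 triflate F5. MeI and K2CO3 then give the O5 triflate O8 methyl ether F6, and reduction of the triflate with Pd(OAc)2, dppf, HCO2H and Et3N in DMF at 60 °C returns to the route at 15.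

**Step 10.** The most likely failure is slow saturation of the tetrasubstituted C2=C3 bond, which gives time for loss of hydrogen from the 1,4-dihydronaphthalene to a naphthalene (destroying C1) or for hydrogenolysis of the allylic C10–O bond on palladium. The fallback uses hydroxyl-directed homogeneous hydrogenation and moves the epimerization to the aldehyde level. It sets out from 15, which DIBAL-H in CH2Cl2 at −78 °C reduces to the C9 allylic alcohol F7. [Ir(cod)(PCy3)(py)]PF6 and H2 in CH2Cl2 then deliver hydrogen to the face away from the aryl group and give the all-cis C9 alcohol F8, with both benzyl and silyl ethers intact. Dess–Martin periodinane gives the cis aldehyde F9, DBU equilibrates it to the trans aldehyde F10, and NaBH4 gives the trans C9 alcohol with the aryl benzyl ether still in place F11. Hydrogenolysis with H2 and Pd/C in EtOAc returns to the route at 18.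

**Step 13.** The most likely failure is poor site selection among the three methoxy groups of ring A, because the O8 methyl group is also twisted out of the ring plane, or oxidation of the electron-rich phenoxides at 110 °C. The fallback frees O7 while the neighbouring O8 is still a phenol and carries O7 as a benzyl ether. It sets out from 14, whose 2-methoxyphenol unit is oxidatively demethylated with stabilized 2-iodoxybenzoic acid in THF to the 7,8-ortho-quinone F12, reduced in the same flask with Na2S2O4 to the 7,8-catechol F13. One equivalent of BnBr with K2CO3 in acetone alkylates the less hindered hydroxyl and gives the O7 benzyl ether F14, and MeI with K2CO3 in DMF gives the O7 benzyl O8 methyl ether F15. The conditions of steps 10 to 12 then follow: hydrogenation cleaves both benzyl ethers and gives the all-cis ester with free O7 F16, NaOMe gives the all-trans ester with free O7 F17, and LiAlH4 returns to the route at 19.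

## Further compounds

F1 | step 7 | methyl (1R,4aS,8aR)-1-[4-(benzyloxy)-3-methoxyphenyl]-6,7-dimethoxy-5,8-dioxo-3-{[(triisopropylsilyl)oxy]methyl}-1,4,4a,5,8,8a-hexahydronaphthalene-2-carboxylate (mirror image of 12) | COc1cc([C@H]2[C@H]3C(=O)C(OC)=C(OC)C(=O)[C@H]3CC(CO[Si](C(C)C)(C(C)C)C(C)C)=C2C(=O)OC)ccc1OCc1ccccc1
F2 | step 7 | mirror-image C5 carbinol (mirror image of 13, C5 configuration left open) | COc1cc([C@H]2[C@H]3C(=O)C(OC)=C(OC)C(O)[C@H]3CC(CO[Si](C(C)C)(C(C)C)C(C)C)=C2C(=O)OC)ccc1OCc1ccccc1
F3 | step 7 | methyl (1S)-1-[4-(benzyloxy)-3-methoxyphenyl]-8-hydroxy-6,7-dimethoxy-3-{[(triisopropylsilyl)oxy]methyl}-1,4-dihydronaphthalene-2-carboxylate (mirror image of 14) | COc1cc([C@H]2c3c(O)c(OC)c(OC)cc3CC(CO[Si](C(C)C)(C(C)C)C(C)C)=C2C(=O)OC)ccc1OCc1ccccc1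
F4 | step 8 | methyl 1-[4-(benzyloxy)-3-methoxyphenyl]-5,8-dihydroxy-6,7-dimethoxy-3-{[(triisopropylsilyl)oxy]methyl}-1,4-dihydronaphthalene-2-carboxylate (C1 as in 14) | COc1cc([C@@H]2c3c(O)c(OC)c(OC)c(O)c3CC(CO[Si](C(C)C)(C(C)C)C(C)C)=C2C(=O)OC)ccc1OCc1ccccc1
F5 | step 8 | methyl 1-[4-(benzyloxy)-3-methoxyphenyl]-8-hydroxy-6,7-dimethoxy-5-[(trifluoromethanesulfonyl)oxy]-3-{[(triisopropylsilyl)oxy]methyl}-1,4-dihydronaphthalene-2-carboxylate (C1 as in 14) | COc1cc([C@@H]2c3c(O)c(OC)c(OC)c(OS(=O)(=O)C(F)(F)F)c3CC(CO[Si](C(C)C)(C(C)C)C(C)C)=C2C(=O)OC)ccc1OCc1ccccc1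
F6 | step 8 | methyl 1-[4-(benzyloxy)-3-methoxyphenyl]-6,7,8-trimethoxy-5-[(trifluoromethanesulfonyl)oxy]-3-{[(triisopropylsilyl)oxy]methyl}-1,4-dihydronaphthalene-2-carboxylate (C1 as in 14) | COc1cc([C@@H]2c3c(OC)c(OC)c(OC)c(OS(=O)(=O)C(F)(F)F)c3CC(CO[Si](C(C)C)(C(C)C)C(C)C)=C2C(=O)OC)ccc1OCc1ccccc1
F7 | step 10 | {1-[4-(benzyloxy)-3-methoxyphenyl]-6,7,8-trimethoxy-3-{[(triisopropylsilyl)oxy]methyl}-1,4-dihydronaphthalen-2-yl}methanol (C1 as in 15) | COc1cc([C@@H]2c3c(OC)c(OC)c(OC)cc3CC(CO[Si](C(C)C)(C(C)C)C(C)C)=C2CO)ccc1OCc1ccccc1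
F8 | step 10 | {1-[4-(benzyloxy)-3-methoxyphenyl]-6,7,8-trimethoxy-3-{[(triisopropylsilyl)oxy]methyl}-1,2,3,4-tetrahydronaphthalen-2-yl}methanol (1,2-cis, 2,3-cis) | COc1cc([C@@H]2c3c(OC)c(OC)c(OC)cc3C[C@H](CO[Si](C(C)C)(C(C)C)C(C)C)[C@@H]2CO)ccc1OCc1ccccc1
F9 | step 10 | 1-[4-(benzyloxy)-3-methoxyphenyl]-6,7,8-trimethoxy-3-{[(triisopropylsilyl)oxy]methyl}-1,2,3,4-tetrahydronaphthalene-2-carbaldehyde (1,2-cis, 2,3-cis) | COc1cc([C@@H]2c3c(OC)c(OC)c(OC)cc3C[C@H](CO[Si](C(C)C)(C(C)C)C(C)C)[C@@H]2C=O)ccc1OCc1ccccc1
F10 | step 10 | 1-[4-(benzyloxy)-3-methoxyphenyl]-6,7,8-trimethoxy-3-{[(triisopropylsilyl)oxy]methyl}-1,2,3,4-tetrahydronaphthalene-2-carbaldehyde (1,2-trans, 2,3-trans) | COc1cc([C@@H]2c3c(OC)c(OC)c(OC)cc3C[C@H](CO[Si](C(C)C)(C(C)C)C(C)C)[C@H]2C=O)ccc1OCc1ccccc1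
F11 | step 10 | {1-[4-(benzyloxy)-3-methoxyphenyl]-6,7,8-trimethoxy-3-{[(triisopropylsilyl)oxy]methyl}-1,2,3,4-tetrahydronaphthalen-2-yl}methanol (1,2-trans, 2,3-trans) | COc1cc([C@@H]2c3c(OC)c(OC)c(OC)cc3C[C@H](CO[Si](C(C)C)(C(C)C)C(C)C)[C@H]2CO)ccc1OCc1ccccc1
F12 | step 13 | methyl 1-[4-(benzyloxy)-3-methoxyphenyl]-6-methoxy-7,8-dioxo-3-{[(triisopropylsilyl)oxy]methyl}-1,4,7,8-tetrahydronaphthalene-2-carboxylate (C1 as in 14) | COc1cc([C@@H]2C3=C(C=C(OC)C(=O)C3=O)CC(CO[Si](C(C)C)(C(C)C)C(C)C)=C2C(=O)OC)ccc1OCc1ccccc1
F13 | step 13 | methyl 1-[4-(benzyloxy)-3-methoxyphenyl]-7,8-dihydroxy-6-methoxy-3-{[(triisopropylsilyl)oxy]methyl}-1,4-dihydronaphthalene-2-carboxylate (C1 as in 14) | COc1cc([C@@H]2c3c(O)c(O)c(OC)cc3CC(CO[Si](C(C)C)(C(C)C)C(C)C)=C2C(=O)OC)ccc1OCc1ccccc1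
F14 | step 13 | methyl 7-(benzyloxy)-1-[4-(benzyloxy)-3-methoxyphenyl]-8-hydroxy-6-methoxy-3-{[(triisopropylsilyl)oxy]methyl}-1,4-dihydronaphthalene-2-carboxylate (C1 as in 14) | COc1cc([C@@H]2c3c(O)c(OCc4ccccc4)c(OC)cc3CC(CO[Si](C(C)C)(C(C)C)C(C)C)=C2C(=O)OC)ccc1OCc1ccccc1
F15 | step 13 | methyl 7-(benzyloxy)-1-[4-(benzyloxy)-3-methoxyphenyl]-6,8-dimethoxy-3-{[(triisopropylsilyl)oxy]methyl}-1,4-dihydronaphthalene-2-carboxylate (C1 as in 14) | COc1cc([C@@H]2c3c(OC)c(OCc4ccccc4)c(OC)cc3CC(CO[Si](C(C)C)(C(C)C)C(C)C)=C2C(=O)OC)ccc1OCc1ccccc1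
F16 | step 13 | methyl 7-hydroxy-1-(4-hydroxy-3-methoxyphenyl)-6,8-dimethoxy-3-{[(triisopropylsilyl)oxy]methyl}-1,2,3,4-tetrahydronaphthalene-2-carboxylate (1,2-cis, 2,3-cis) | COc1cc([C@@H]2c3c(OC)c(O)c(OC)cc3C[C@H](CO[Si](C(C)C)(C(C)C)C(C)C)[C@@H]2C(=O)OC)ccc1O
F17 | step 13 | methyl 7-hydroxy-1-(4-hydroxy-3-methoxyphenyl)-6,8-dimethoxy-3-{[(triisopropylsilyl)oxy]methyl}-1,2,3,4-tetrahydronaphthalene-2-carboxylate (1,2-trans, 2,3-trans) | COc1cc([C@@H]2c3c(OC)c(O)c(OC)cc3C[C@H](CO[Si](C(C)C)(C(C)C)C(C)C)[C@H]2C(=O)OC)ccc1O
A1 | alternative 1 | anti-4-{[(E)-3-(4-hydroxy-3-methoxyphenyl)prop-2-enoyl]oxy}pentan-2-yl (E)-3-(4-hydroxy-3,5-dimethoxyphenyl)prop-2-enoate (one enantiomer, hand of the tether not drawn here or in A2) | COc1cc(/C=C/C(=O)OC(C)CC(C)OC(=O)/C=C/c2cc(OC)c(O)c(OC)c2)ccc1O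
A2 | alternative 1 | tether-bridged trans-1-(4-hydroxy-3-methoxyphenyl)-7-hydroxy-6,8-dimethoxy-1,2-dihydronaphthalene-2,3-dicarboxylate of anti-pentane-2,4-diol | COc1cc([C@@H]2c3c(cc(OC)c(O)c3OC)C=C4C(=O)OC(C)CC(C)OC(=O)[C@@H]24)ccc1O
A3 | alternative 2 | 4-{4-(benzyloxy)-2-[hydroxy(4-hydroxy-3-methoxyphenyl)methyl]-3,5-dimethoxyphenyl}-3-{[tert-butyl(dimethyl)silyl]oxymethyl}butanal (carbinol configuration left open) | O=CC[C@@H](CO[Si](C)(C)C(C)(C)C)Cc1cc(OC)c(OCc2ccccc2)c(OC)c1C(O)c1ccc(O)c(OC)c1
A4 | alternative 2 | 7-(benzyloxy)-1-(4-hydroxy-3-methoxyphenyl)-6,8-dimethoxy-3-{[tert-butyl(dimethyl)silyl]oxymethyl}-1,2,3,4-tetrahydronaphthalene-2-carbaldehyde (all trans) | COc1cc([C@@H]2c3c(cc(OC)c(OCc4ccccc4)c3OC)C[C@H](CO[Si](C)(C)C(C)(C)C)[C@H]2C=O)ccc1O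
A5 | alternative 3 | 4-(benzyloxy)-2-[4-(benzyloxy)-3-methoxybenzyl]-3,5-dimethoxybenzaldehyde | O=Cc1cc(OC)c(OCc2ccccc2)c(OC)c1Cc1ccc(OCc2ccccc2)c(OC)c1
A6 | alternative 3 | bis[(1R,2S,5R)-5-methyl-2-(propan-2-yl)cyclohexyl] (E)-but-2-enedioate (di-(−)-menthyl fumarate) | CC(C)[C@@H]1CC[C@@H](C)C[C@H]1OC(=O)/C=C/C(=O)O[C@@H]1C[C@H](C)CC[C@H]1C(C)C
A7 | alternative 3 | di-(−)-menthyl 7-(benzyloxy)-1-[4-(benzyloxy)-3-methoxyphenyl]-4-hydroxy-6,8-dimethoxy-1,2,3,4-tetrahydronaphthalene-2,3-dicarboxylate (1,2-trans, 2,3-trans, 3,4-cis) | COc1cc([C@@H]2c3c(cc(OC)c(OCc4ccccc4)c3OC)[C@H](O)[C@H](C(=O)O[C@@H]5C[C@H](C)CC[C@H]5C(C)C)[C@H]2C(=O)O[C@@H]6C[C@H](C)CC[C@H]6C(C)C)ccc1OCc1ccccc1
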